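Retrosynthesis: the C1=C8a/C8=O unsaturation of the left ring is removed first (formal addition of H2 gives an isochroman–isochromanone dimer). The C7–CH2 bond is then cut to a left isochroman diol and a C7'-aminomethylated lactone. Both halves go back to one (3R,4S)-3,4,5-trimethylisochroman, cut at C1 (formaldehyde) and at the aryl–C4 bond (aryl Grignard plus epoxide).
Forward order: the arene is bought; the pyran ring is closed once, by oxa-Pictet–Spengler cyclisation; one portion is oxidised at C1 to the lactone; the halves are joined through the CH2 bridge; the left carbocycle is dearomatised in the last step.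
Stereochemistry: C4/C4' come from SN2 inversion when the aryl copper species opens (2S,3S)-2,3-epoxybutane, made from (2S,3S)-butane-2,3-diol. C3/C3' come from Mitsunobu inversion of the resulting carbinol. No later step touches C3–O or C4–aryl.
Enabling feature: in the left 2-benzopyran the C1 methylene lies between O2 and C8a, para to the C6 hydroxyl and ortho to the C8 hydroxyl, so it is the one position that gives up hydride easily. The right 2-benzopyran already has C1' as a lactone carbonyl, and once the bridge joins C7 to C7' every carbon of both carbocycles is substituted.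

Key step: step 16

Remark: the target is drawn as its C8-keto/C6-enol tautomer; the C6-keto/C8-enol form differs only by a proton shift between O6 and O8 and is assumed to equilibrate with it.
Remark: the phenols are carried as benzyl ethers, because exhaustive O-demethylation of a resorcinol dimethyl ether beside an acid-labile benzylic ether is unreliable, whereas hydrogenolysis is neutral; the dibenzyl ether of the aryl bromide is made in one step from 5-bromoresorcinol.

Step 1
Reactants: 1 5-bromobenzene-1,3-diol (5-bromoresorcinol)
Product: 2 1,3-bis(benzyloxy)-5-bromobenzene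
Conditions: BnBr (2.2 equiv), K2CO3, DMF, 60 °C
Reagents that add atoms: benzyl bromide, BrCc1ccccc1
Why: Double Williamson etherification (SN2 of the two phenoxides on benzyl bromide) should be clean on this unhindered resorcinol and installs ethers that can later be removed without acid or nucleophile.

Step 2
Reactants: 2 1,3-bis(benzyloxy)-5-bromobenzene
Product: 4 2,4-bis(benzyloxy)-6-bromobenzaldehyde, via iminium chloride 3 (not isolated)
Conditions: POCl3 (1.5 equiv), DMF, 0 → 80 °C; then ice-water, aq. NaOAc
Reagents that add atoms: N,N-dimethylformamide, CN(C)C=O; water, O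
Why: Vilsmeier–Haack formylation should take place at the ring carbon next to bromine, which is para to one benzyloxy group and ortho to the other and less hindered than the carbon between the two ethers; hydrolysis of iminium salt 3 on work-up releases the aldehyde.

Step 3
Reactants: 4 2,4-bis(benzyloxy)-6-bromobenzaldehyde
Product: 6 1,5-bis(benzyloxy)-3-bromo-2-methylbenzene, via benzylic alcohol 5 (not isolated)
Conditions: Et3SiH (3 equiv), TFA, CH2Cl2, 0 °C → rt
Reagents that add atoms: none
Why: Ionic hydrogenation: hydride transfer to the protonated aldehyde gives benzylic alcohol 5, which ionises in TFA to a cation stabilised by the ortho- and para-benzyloxy groups and accepts a second hydride, leaving the aryl bromide and the benzyl ethers untouched.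

Step 4
Reactants: 7 (2S,3S)-butane-2,3-diol
Product: 8 (2S,3R)-3-bromobutan-2-yl acetate (erythro)
Conditions: HBr (33% in AcOH), 0 °C → rt
Reagents that add atoms: hydrogen bromide, Br; acetic acid, CC(=O)O
Why: Bromoacetate formation from a 1,2-diol runs through the cyclic acetoxonium ion, formed with both C–O bonds intact, and bromide opens it by SN2 with inversion at one of the two equivalent carbons.

Step 5
Reactants: 8 (2S,3R)-3-bromobutan-2-yl acetate
Product: 10 (2S,3S)-2,3-dimethyloxirane (trans-2,3-epoxybutane), via bromohydrin 9 (not isolated)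
Conditions: 50% aq. KOH, 20 → 90 °C, epoxide distilled out as formed; dried over CaH2
Reagents that add atoms: none
Why: Saponification to bromohydrin 9 and intramolecular Williamson closure invert the bromine-bearing carbon a second time, so the trans-(2S,3S) epoxide should result with net retention of the diol configuration, and its low boiling point lets it leave the basic medium at once.

Step 6
Reactants: 6 1,5-bis(benzyloxy)-3-bromo-2-methylbenzene; 10 (2S,3S)-2,3-dimethyloxirane
Product: 12 (2S,3S)-3-[3,5-bis(benzyloxy)-2-methylphenyl]butan-2-ol (erythro), via aryl Grignard reagent 11 (not isolated)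
Conditions: Mg turnings (activated with 1,2-dibromoethane), THF, reflux; then CuI (10 mol%), 10 (1.5 equiv), THF, −30 °C → rt; aq. NH4Cl
Reagents that add atoms: none
Why: Copper-catalysed SN2 opening of the C2-symmetric epoxide by aryl Grignard reagent 11 (both epoxide carbons are equivalent) inverts the attacked carbon and thereby sets the aryl-bearing centre, the later C4 and C4', as S, while the carbinol carbon keeps its S configuration.

Step 7
Reactants: 12 (2S,3S)-3-[3,5-bis(benzyloxy)-2-methylphenyl]butan-2-ol
Product: 13 (2R,3S)-3-[3,5-bis(benzyloxy)-2-methylphenyl]butan-2-yl 4-nitrobenzoate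
Conditions: 4-O2NC6H4CO2H (2 equiv), PPh3 (2 equiv), DIAD (2 equiv), THF, 0 °C → rt
Reagents that add atoms: 4-nitrobenzoic acid, O=C(O)c1ccc(cc1)[N+](=O)[O-]
Why: Mitsunobu reaction with the acidic 4-nitrobenzoic acid, the usual choice for hindered secondary alcohols: carboxylate displaces the alkoxyphosphonium ion by SN2 and inverts the carbinol carbon to R (the later C3 and C3'), and aryl participation is not expected because the ipso carbon is meta to both ether oxygens.

Step 8
Reactants: 13 (2R,3S)-3-[3,5-bis(benzyloxy)-2-methylphenyl]butan-2-yl 4-nitrobenzoate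
Product: 14 (2R,3S)-3-[3,5-bis(benzyloxy)-2-methylphenyl]butan-2-ol (threo)
Conditions: K2CO3 (0.3 equiv), MeOH/THF, rt
Reagents that add atoms: none
Why: Base-catalysed methanolysis (transesterification) of the activated aryl ester cleaves the acyl–oxygen bond only, so the inverted carbinol configuration is retained.

Step 9
Reactants: 14 (2R,3S)-3-[3,5-bis(benzyloxy)-2-methylphenyl]butan-2-ol; 15 formaldehyde (used as paraformaldehyde)
Product: 16 (3R,4S)-6,8-bis(benzyloxy)-3,4,5-trimethylisochroman
Conditions: (CH2O)n (2 equiv), TsOH·H2O (20 mol%), toluene, 60 °C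
Reagents that add atoms: none
Why: Oxa-Pictet–Spengler cyclisation: the alcohol and formaldehyde give an O-tethered oxocarbenium ion that is attacked in a 6-endo-trig Friedel–Crafts closure by the only ring carbon ortho to the side chain (para to one benzyloxy group, ortho to the other); no stereocentre is formed or disturbed.

Step 10
Reactants: 16 (3R,4S)-6,8-bis(benzyloxy)-3,4,5-trimethylisochroman
Product: 17 (3R,4S)-3,4,5-trimethylisochroman-6,8-diol
Conditions: H2 (1 atm), 10% Pd/C, EtOAc, rt
Reagents that add atoms: none
Why: Hydrogenolysis of the two aryl benzyl ethers; under neutral conditions at atmospheric pressure the cyclic benzylic C1–O2 ether should be cleaved far more slowly than the O-benzyl aryl ethers.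

Step 11
Reactants: 16 (3R,4S)-6,8-bis(benzyloxy)-3,4,5-trimethylisochroman
Product: 18 (3R,4S)-6,8-bis(benzyloxy)-3,4,5-trimethylisochroman-1-ol (lactol, both C1 epimers)
Conditions: DDQ (1.2 equiv), CH2Cl2/H2O (10:1), 0 °C → rt
Reagents that add atoms: water, O
Why: DDQ oxidation of an electron-rich isochroman at C1: hydride leaves from the C–H that is benzylic, next to the ring oxygen and para/ortho to the two benzyloxy groups, and water traps the oxocarbenium ion as the lactol, whose C1 configuration is irrelevant because C1 becomes a carbonyl in the next step.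

Step 12
Reactants: 18 (3R,4S)-6,8-bis(benzyloxy)-3,4,5-trimethylisochroman-1-ol
Product: 19 (3R,4S)-6,8-bis(benzyloxy)-3,4,5-trimethylisochroman-1-one
Conditions: TEMPO (10 mol%), PhI(OAc)2 (1.5 equiv), CH2Cl2, rt
Reagents that add atoms: none
Why: Oxoammonium-mediated oxidation of a lactol to the lactone is mild and metal-free and should not affect the benzyl ethers or the benzylic C4–H.

Step 13
Reactants: 19 (3R,4S)-6,8-bis(benzyloxy)-3,4,5-trimethylisochroman-1-one
Product: 20 (3R,4S)-6,8-dihydroxy-3,4,5-trimethylisochroman-1-one
Conditions: H2 (1 atm), 10% Pd/C, EtOAc/MeOH, rt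
Reagents that add atoms: none
Why: Hydrogenolysis of the aryl benzyl ethers; the lactone C3–O bond is not benzylic and the ester is inert under these conditions.

Step 14
Reactants: 20 (3R,4S)-6,8-dihydroxy-3,4,5-trimethylisochroman-1-one; 21 N,N-dimethylmethyleneiminium iodide (Eschenmoser salt)
Product: 22 (3R,4S)-7-[(dimethylamino)methyl]-6,8-dihydroxy-3,4,5-trimethylisochroman-1-one
Conditions: 21 (1.1 equiv), K2CO3 (1.2 equiv), MeCN, 0 °C → rt
Reagents that add atoms: none
Why: Mannich aminomethylation of a phenol with a preformed iminium salt: the phenoxide reacts through C7, the only unsubstituted ring carbon and ortho to both hydroxyls, and any O-aminomethylation is reversible.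

Step 15
Reactants: 17 (3R,4S)-3,4,5-trimethylisochroman-6,8-diol; 22 (3R,4S)-7-[(dimethylamino)methyl]-6,8-dihydroxy-3,4,5-trimethylisochroman-1-one
Product: 24 (3R,4S)-7-{[(3R,4S)-6,8-dihydroxy-3,4,5-trimethylisochroman-7-yl]methyl}-6,8-dihydroxy-3,4,5-trimethylisochroman-1-one, via ortho-quinone methide 23 (not isolated)
Conditions: 17 (2 equiv), degassed 1,4-dioxane, 100 °C, slow Ar stream
Reagents that add atoms: none
Why: Thermal elimination of dimethylamine from the ortho-hydroxybenzylamine (retro-Mannich type) gives ortho-quinone methide 23, which is captured by conjugate, Friedel–Crafts-type addition of C7 of diol 17, its only free ring carbon, and rearomatises; excess 17 and removal of the amine favour cross-coupling over oligomerisation of 23.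

Step 16
Reactants: 24 (3R,4S)-7-{[(3R,4S)-6,8-dihydroxy-3,4,5-trimethylisochroman-7-yl]methyl}-6,8-dihydroxy-3,4,5-trimethylisochroman-1-one
Product: 25 dicitrinone G
Conditions: DDQ (1.0 equiv), anhydrous 1,4-dioxane, 4 Å molecular sieves, 15 °C → rt, Ar, dark
Reagents that add atoms: none
Why: After charge-transfer complexation with the electron-rich left ring, DDQ should take hydride from C1–H, the single C–H of 24 that is benzylic, attached to the ring oxygen O2, para to the C6 hydroxyl and ortho to the C8 hydroxyl; the delocalised oxocarbenium–phenoxonium ion then gives a phenolic proton to the reduced quinone and settles as the neutral push-pull quinone methide, written as its C8-keto/C6-enol tautomer. The closest known reaction type is the quinone or bromine dehydrogenation of 6,8-dihydroxyisochromans of the dihydrocitrinin family to the citrinin chromophore, a special case of the DDQ oxidation of para-hydroxybenzyl ethers to para-quinone methides. No ring closes and no stereocentre is created; only the C1–C8a bond is desaturated and C3/C4 are not involved. The step needs chemoselectivity for C1–H over the diarylmethane bridge, the C5 methyl group and C4–H: the oxygen next to C1 singles out that position, the bridge CH2 is crowded by four ortho substituents and borders the electron-poor lactone ring, C4–H is meta to both hydroxyls, and the right ring is deactivated by its conjugated lactone carbonyl. One equivalent of oxidant and strict exclusion of water are meant to prevent hydration at C1 to the lactol and further oxidation to the bis-lactone.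

Compound list
1 | 5-bromobenzene-1,3-diol (5-bromoresorcinol) | Oc1cc(O)cc(Br)c1 | starting material
2 | 1,3-bis(benzyloxy)-5-bromobenzene | Brc1cc(OCc2ccccc2)cc(OCc2ccccc2)c1 | intermediate
3 | N-{[2,4-bis(benzyloxy)-6-bromophenyl]methylidene}-N-methylmethanaminium chloride | C[N+](C)=Cc1c(Br)cc(OCc2ccccc2)cc1OCc1ccccc1.[Cl-] | intermediate
4 | 2,4-bis(benzyloxy)-6-bromobenzaldehyde | O=Cc1c(Br)cc(OCc2ccccc2)cc1OCc1ccccc1 | intermediate
5 | [2,4-bis(benzyloxy)-6-bromophenyl]methanol | OCc1c(Br)cc(OCc2ccccc2)cc1OCc1ccccc1 | intermediate
6 | 1,5-bis(benzyloxy)-3-bromo-2-methylbenzene | Cc1c(Br)cc(OCc2ccccc2)cc1OCc1ccccc1 | intermediate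
7 | (2S,3S)-butane-2,3-diol | C[C@H](O)[C@H](C)O | starting material
8 | (2S,3R)-3-bromobutan-2-yl acetate | C[C@H](OC(C)=O)[C@@H](C)Br | intermediate
9 | (2S,3R)-3-bromobutan-2-ol (formed as its potassium alkoxide) | C[C@H](O)[C@@H](C)Br | intermediate
10 | (2S,3S)-2,3-dimethyloxirane (trans-2,3-epoxybutane) | C[C@@H]1O[C@H]1C | intermediate
11 | [3,5-bis(benzyloxy)-2-methylphenyl]magnesium bromide | Cc1c([Mg]Br)cc(OCc2ccccc2)cc1OCc1ccccc1 | intermediate
12 | (2S,3S)-3-[3,5-bis(benzyloxy)-2-methylphenyl]butan-2-ol (erythro) | C[C@H](O)[C@@H](C)c1cc(OCc2ccccc2)cc(OCc2ccccc2)c1C | intermediate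
13 | (2R,3S)-3-[3,5-bis(benzyloxy)-2-methylphenyl]butan-2-yl 4-nitrobenzoate | C[C@@H](OC(=O)c1ccc(cc1)[N+](=O)[O-])[C@@H](C)c1cc(OCc2ccccc2)cc(OCc2ccccc2)c1C | intermediate
14 | (2R,3S)-3-[3,5-bis(benzyloxy)-2-methylphenyl]butan-2-ol (threo) | C[C@@H](O)[C@@H](C)c1cc(OCc2ccccc2)cc(OCc2ccccc2)c1C | intermediate
15 | formaldehyde (used as paraformaldehyde) | C=O | starting material
16 | (3R,4S)-6,8-bis(benzyloxy)-3,4,5-trimethylisochroman | Cc1c(OCc3ccccc3)cc(OCc4ccccc4)c2c1[C@H](C)[C@@H](C)OC2 | intermediate
17 | (3R,4S)-3,4,5-trimethylisochroman-6,8-diol | Cc1c(O)cc(O)c2c1[C@H](C)[C@@H](C)OC2 | intermediate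
18 | (3R,4S)-6,8-bis(benzyloxy)-3,4,5-trimethylisochroman-1-ol (lactol, both C1 epimers) | Cc1c(OCc3ccccc3)cc(OCc4ccccc4)c2c1[C@H](C)[C@@H](C)OC2O | intermediate
19 | (3R,4S)-6,8-bis(benzyloxy)-3,4,5-trimethylisochroman-1-one | Cc1c(OCc3ccccc3)cc(OCc4ccccc4)c2c1[C@H](C)[C@@H](C)OC2=O | intermediate
20 | (3R,4S)-6,8-dihydroxy-3,4,5-trimethylisochroman-1-one | Cc1c(O)cc(O)c2c1[C@H](C)[C@@H](C)OC2=O | intermediate
21 | N,N-dimethylmethyleneiminium iodide (Eschenmoser salt) | C=[N+](C)C.[I-] | starting material
22 | (3R,4S)-7-[(dimethylamino)methyl]-6,8-dihydroxy-3,4,5-trimethylisochroman-1-one | CN(C)Cc1c(O)c(C)c2c(c1O)C(=O)O[C@H](C)[C@H]2C | intermediate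
23 | (3R,4S)-8-hydroxy-3,4,5-trimethyl-7-methylidene-3,4-dihydro-1H-isochromene-1,6(7H)-dione (ortho-quinone methide of the lactone half) | C=C1C(=O)C(C)=C2[C@H](C)[C@@H](C)OC(=O)C2=C1O | intermediate
24 | (3R,4S)-7-{[(3R,4S)-6,8-dihydroxy-3,4,5-trimethylisochroman-7-yl]methyl}-6,8-dihydroxy-3,4,5-trimethylisochroman-1-one | Cc1c(O)c(Cc2c(O)c(C)c3c(c2O)C(=O)O[C@H](C)[C@H]3C)c(O)c4c1[C@H](C)[C@@H](C)OC4 | intermediate
25 | dicitrinone G, (3R,4S)-6,8-dihydroxy-7-{[(3R,4S)-6-hydroxy-3,4,5-trimethyl-8-oxo-3,4-dihydro-8H-isochromen-7-yl]methyl}-3,4,5-trimethylisochroman-1-one | CC1=C2C(=CO[C@H](C)[C@H]2C)C(=O)C(Cc2c(O)c(C)c3c(c2O)C(=O)O[C@H](C)[C@H]3C)=C1O | target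

Total step count: 16.
Longest linear sequence: 13 steps (steps 1, 2, 3, 6, 7, 8, 9, 11, 12, 13, 14, 15, 16).

Steps most likely to fail

Step 16. The oxidant may engage the tetraphenol at the wrong site: oxidation at the bridge or at its ipso carbon followed by spirocyclisation onto a neighbouring phenol, or a second oxidation of the product. The fallback reverses the order of dehydrogenation and union. It sets out from isochroman diol 17, which is treated with DDQ (1 equiv, anhydrous dioxane) to give the monomeric quinone methide decarboxycitrinin F1. This is the same dehydrogenation in its simplest setting, with no second ring and no bridge present. F1 is then heated with Mannich base 22 in dioxane, so that ortho-quinone methide 23 is generated and intercepted by C7 of F1, the central carbon of its vinylogous acid (C6 enol, C8 ketone). Tautomerisation of the adduct returns to the route at 25.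

Step 15. The ortho-quinone methide may be consumed by self-condensation or by re-addition of dimethylamine faster than it is arylated by the second component, or the phenols may be alkylated on oxygen. The fallback changes the electrophile and its mode of activation. It sets out from lactone diol 20, which is formylated at C7 by the Duff reaction (hexamethylenetetramine, TFA, 80 °C, then aq. HCl) to give (3R,4S)-6,8-dihydroxy-3,4,5-trimethyl-1-oxoisochromane-7-carbaldehyde F2. Reduction with NaBH4 (MeOH/THF, 0 °C) gives (3R,4S)-6,8-dihydroxy-7-(hydroxymethyl)-3,4,5-trimethylisochroman-1-one F3. Acid-catalysed Friedel–Crafts benzylation of 17 with F3 (TsOH·H2O cat., dioxane, 40 °C) loses water instead of an amine and keeps the electrophile at low concentration. It returns to the route at 24.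

Step 7. The activated carbinol, flanked by a tertiary benzylic carbon, may eliminate to the alkene or be displaced incompletely, so that inversion is not clean. The fallback replaces substitution by an oxidation–reduction pair. It sets out from erythro alcohol 12, which is oxidised with Dess–Martin periodinane (NaHCO3-buffered, CH2Cl2, 0 °C) to (3S)-3-[3,5-bis(benzyloxy)-2-methylphenyl]butan-2-one F4, under conditions meant to avoid enolisation of the aryl-bearing centre. Reduction with LiBH(s-Bu)3 (THF, −78 °C) under Felkin–Anh control, the aryl group acting as the large substituent, should give the threo alcohol. This returns to the route at 14 without passing through 13.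

Further compounds
F1 | step 16 | decarboxycitrinin, (3R,4S)-6-hydroxy-3,4,5-trimethyl-3,4-dihydro-8H-isochromen-8-one (8-keto tautomer) | CC1=C2C(=CO[C@H](C)[C@H]2C)C(=O)C=C1O
F2 | step 15 | (3R,4S)-6,8-dihydroxy-3,4,5-trimethyl-1-oxoisochromane-7-carbaldehyde | O=Cc1c(O)c(C)c2c(c1O)C(=O)O[C@H](C)[C@H]2C
F3 | step 15 | (3R,4S)-6,8-dihydroxy-7-(hydroxymethyl)-3,4,5-trimethylisochroman-1-one | OCc1c(O)c(C)c2c(c1O)C(=O)O[C@H](C)[C@H]2C
F4 | step 7 | (3S)-3-[3,5-bis(benzyloxy)-2-methylphenyl]butan-2-one | CC(=O)[C@@H](C)c1cc(OCc2ccccc2)cc(OCc2ccccc2)c1C
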